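**Retrosynthetic overview** (bisabolane numbering: ring C1 ester carbon, C2 ketone, C3–C4 ring oxirane, C5 methylene, C6 side-chain carbon; side chain C7/C14 oxirane, C8 ketone, C9=C10, C11–OOH)

1. The C11 hydroperoxide and the E-C9=C10 alkene are removed together by a last-step Schenck ene reaction of a prenyl ketone.
2. The prenyl ketone comes from an α-quaternary epoxy aldehyde by C8–C9 allylation, cross-metathesis and oxidation; the ring oxirane C3–C4 comes from hydroxyl-directed epoxidation after 1,2-reduction of a carvone-type enone.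
3. Key disconnection: the oxirane C7–O–C14, the C8–O bond and the fully substituted stereocentre C7 are removed in one step, back to the bare isopropenyl group of a 6-acyloxycarvone. In the forward sense O2 supplies both oxygen atoms (ene reaction, then titanium/tartrate-controlled transfer of the second oxygen).
4. The 6-acyloxycarvone comes from (R)-carvone, which brings the ring and C6, by α′-hydroxylation and acylation. Order of ring formation: cyclohexane (carvone), side-chain oxirane (step 3), ring oxirane (step 5).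

Key step: step 3

Assumption: the C8 carbinol centre of 12 and 14 is carried as a mixture of epimers and written without configuration, because it is oxidised to the ketone in step 9. Singlet oxygen is written as O2. Why lines use the bisabolane numbering above; compound names use systematic numbering.

**Step 1**
Reactants: 1 (R)-(−)-carvone
Product: 3 (5S,6S)-6-hydroxy-2-methyl-5-(prop-1-en-2-yl)cyclohex-2-en-1-one, via potassium dienolate 2 (not isolated)
Conditions: KHMDS, THF, −78 °C; 2-(phenylsulfonyl)-3-phenyloxaziridine, −78 °C; AcOH quench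
Reagents that add atoms: 2-(phenylsulfonyl)-3-phenyloxaziridine, O=S(=O)(N1OC1c1ccccc1)c1ccccc1
Why: Davis enolate hydroxylation: kinetic α′-deprotonation of the cross-conjugated enone and oxygen transfer to the enolate face anti to the adjacent isopropenyl group should give the trans α′-hydroxy ketone.

**Step 2**
Reactants: 3 (5S,6S)-6-hydroxy-2-methyl-5-(prop-1-en-2-yl)cyclohex-2-en-1-one; 4 isovaleric anhydride
Product: 5 (1S,6S)-3-methyl-2-oxo-6-(prop-1-en-2-yl)cyclohex-3-en-1-yl 3-methylbutanoate
Conditions: Et3N, DMAP (cat.), CH2Cl2, 0 °C to rt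
Reagents that add atoms: isovaleric anhydride (4), CC(C)CC(=O)OC(=O)CC(C)C
Why: DMAP-catalysed acylation (nucleophilic acyl-transfer catalysis) of the only hydroxyl group; no stereocentre is touched and the trans diequatorial arrangement is also the thermodynamic one.

**Step 3**
Reactants: 5 (1S,6S)-3-methyl-2-oxo-6-(prop-1-en-2-yl)cyclohex-3-en-1-yl 3-methylbutanoate
Product: 7 (1S,6R)-6-[(2S)-2-(hydroxymethyl)oxiran-2-yl]-3-methyl-2-oxocyclohex-3-en-1-yl 3-methylbutanoate, via allylic hydroperoxide 6 (not isolated)
Conditions: O2, TPP (1 mol %), hν (λ > 450 nm), CH2Cl2, 0 °C; then 4 Å MS, Ti(OiPr)4 (15 mol %), L-(+)-DET (18 mol %), −20 °C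
Reagents that add atoms: oxygen (sensitised to singlet oxygen), O=O
Why: Schenck ene reaction followed by titanium-mediated oxygen transfer from the allylic hydroperoxide (hydroxy-epoxidation under Sharpless-type tartrate control): singlet oxygen adds to the terminal carbon of the 1,1-disubstituted isopropenyl alkene and takes a methyl hydrogen, so the former =CH2 becomes C8 (CH2OOH) and the former CH3 becomes the C14 methylene of 6; on the Ti–tartrate complex the O–O bond of 6 then epoxidises the C7=C14 bond of a second, alkoxide-bound molecule, each transfer releasing the allylic alcohol that is the substrate of the next, so both new oxygen atoms come from O2. The closest known reaction types are the ene reaction of isopropenyl groups with singlet oxygen, the Ti(IV)-catalysed conversion of allylic hydroperoxides into 2,3-epoxy alcohols, and the Sharpless epoxidation of 2-substituted allyl alcohols. The oxirane C7–O–C14 is closed by concerted oxygen-atom transfer from the titanium-bound alkylperoxide to the π bond, a [2+1] addition and not an exo or endo cyclisation. The new C7 stereocentre is set by the tartrate: L-(+)-DET should deliver oxygen to the face that gives the (2S)-2-(hydroxymethyl)oxirane, the same sense as 2-methylallyl alcohol to (S)-2-methylglycidol, and reagent control should override the neighbouring C6 centre. The step needs chemoselectivity for the isopropenyl group, which is secured because the only other alkene is the electron-poor enone that does not react with singlet oxygen and because irradiation above 450 nm through the sensitiser avoids enone photochemistry; it also needs hydrogen abstraction from the methyl group and not from the ring methine C6–H, which allylic strain holds in the alkene plane where it cannot be abstracted.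

**Step 4**
Reactants: 7 (1S,6R)-6-[(2S)-2-(hydroxymethyl)oxiran-2-yl]-3-methyl-2-oxocyclohex-3-en-1-yl 3-methylbutanoate
Product: 8 (1S,2S,6R)-2-hydroxy-6-[(2S)-2-(hydroxymethyl)oxiran-2-yl]-3-methylcyclohex-3-en-1-yl 3-methylbutanoate
Conditions: NaBH4, CeCl3·7H2O, MeOH, −20 °C
Reagents that add atoms: none
Why: Luche 1,2-reduction: axial hydride delivery to the enone with the C1 ester and C6 side chain pseudo-equatorial should give the pseudo-equatorial C2 alcohol, cis to the side chain and trans to the ester (as carvone gives cis-carveol), and the low temperature and short time keep the isovalerate from migrating.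

**Step 5**
Reactants: 8 (1S,2S,6R)-2-hydroxy-6-[(2S)-2-(hydroxymethyl)oxiran-2-yl]-3-methylcyclohex-3-en-1-yl 3-methylbutanoate
Product: 9 (1R,2R,3S,4R,6S)-2-hydroxy-4-[(2S)-2-(hydroxymethyl)oxiran-2-yl]-1-methyl-7-oxabicyclo[4.1.0]heptan-3-yl 3-methylbutanoate
Conditions: VO(acac)2 (5 mol %), t-BuOOH, CH2Cl2, 0 °C to rt
Reagents that add atoms: tert-butyl hydroperoxide, CC(C)(C)OO
Why: Vanadium-catalysed hydroxyl-directed epoxidation of the cyclic allylic alcohol: the C2 vanadate delivers oxygen to the C3=C4 face syn to the hydroxyl group, which sets C3 and C4 with the oxirane cis to the C6 side chain, and no other alkene is left to compete.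

**Step 6**
Reactants: 9 (1R,2R,3S,4R,6S)-2-hydroxy-4-[(2S)-2-(hydroxymethyl)oxiran-2-yl]-1-methyl-7-oxabicyclo[4.1.0]heptan-3-yl 3-methylbutanoate
Product: 10 (1R,2R,3S,4R,6S)-4-[(2R)-2-formyloxiran-2-yl]-2-hydroxy-1-methyl-7-oxabicyclo[4.1.0]heptan-3-yl 3-methylbutanoate
Conditions: TEMPO (10 mol %), PhI(OAc)2, CH2Cl2, rt
Reagents that add atoms: none
Why: Oxoammonium (TEMPO/PhI(OAc)2) oxidation is selective for the primary alcohol over the hindered secondary C2 carbinol and gives an α-quaternary epoxy aldehyde that cannot epimerise.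

**Step 7**
Reactants: 10 (1R,2R,3S,4R,6S)-4-[(2R)-2-formyloxiran-2-yl]-2-hydroxy-1-methyl-7-oxabicyclo[4.1.0]heptan-3-yl 3-methylbutanoate; 11 allyl bromide
Product: 12 (1R,2R,3S,4R,6S)-2-hydroxy-4-[(2R)-2-(1-hydroxybut-3-en-1-yl)oxiran-2-yl]-1-methyl-7-oxabicyclo[4.1.0]heptan-3-yl 3-methylbutanoate
Conditions: In powder, THF/H2O (1:1), rt
Reagents that add atoms: allyl bromide (11), C=CCBr
Why: Indium-mediated Barbier allylation adds only to the aldehyde and tolerates the free hydroxyl group, the ester and both oxiranes; the new C8 carbinol forms as a mixture of epimers, which is removed by the oxidation in step 9.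

**Step 8**
Reactants: 12 (1R,2R,3S,4R,6S)-2-hydroxy-4-[(2R)-2-(1-hydroxybut-3-en-1-yl)oxiran-2-yl]-1-methyl-7-oxabicyclo[4.1.0]heptan-3-yl 3-methylbutanoate; 13 2-methyl-2-butene
Product: 14 (1R,2R,3S,4R,6S)-2-hydroxy-4-[(2R)-2-(1-hydroxy-4-methylpent-3-en-1-yl)oxiran-2-yl]-1-methyl-7-oxabicyclo[4.1.0]heptan-3-yl 3-methylbutanoate
Conditions: Grubbs second-generation catalyst (5 mol %), 2-methyl-2-butene (excess), CH2Cl2, 40 °C
Reagents that add atoms: 2-methyl-2-butene (13), CC=C(C)C
Why: Olefin cross-metathesis of the terminal alkene with 2-methyl-2-butene exchanges the methylene for an isopropylidene unit and gives the prenyl group without forming a stereocentre.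

**Step 9**
Reactants: 14 (1R,2R,3S,4R,6S)-2-hydroxy-4-[(2R)-2-(1-hydroxy-4-methylpent-3-en-1-yl)oxiran-2-yl]-1-methyl-7-oxabicyclo[4.1.0]heptan-3-yl 3-methylbutanoate
Product: 15 (1S,3S,4R,6S)-1-methyl-4-[(2R)-2-(4-methylpent-3-enoyl)oxiran-2-yl]-2-oxo-7-oxabicyclo[4.1.0]heptan-3-yl 3-methylbutanoate
Conditions: Dess–Martin periodinane, NaHCO3, CH2Cl2, 0 °C to rt
Reagents that add atoms: none
Why: Dess–Martin oxidation of both secondary carbinols under buffered, non-basic conditions should give the ring ketone and the β,γ-unsaturated side-chain ketone without moving the C10=C11 double bond into conjugation or epimerising C1.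

**Step 10**
Reactants: 15 (1S,3S,4R,6S)-1-methyl-4-[(2R)-2-(4-methylpent-3-enoyl)oxiran-2-yl]-2-oxo-7-oxabicyclo[4.1.0]heptan-3-yl 3-methylbutanoate
Product: 16 (1S,3S,4R,6S)-4-{(2R)-2-[(2E)-4-hydroperoxy-4-methylpent-2-enoyl]oxiran-2-yl}-1-methyl-2-oxo-7-oxabicyclo[4.1.0]heptan-3-yl 3-methylbutanoate
Conditions: O2, TPP (0.5 mol %), hν (λ > 450 nm), CH2Cl2, −20 °C
Reagents that add atoms: oxygen (sensitised to singlet oxygen), O=O
Why: Schenck ene reaction: singlet oxygen adds to C11 of the trisubstituted alkene and abstracts an allylic hydrogen from C9, which is activated by the C8 carbonyl and lies on the more substituted side of the alkene (cis effect), so the double bond should move to E-C9=C10 in conjugation with the ketone and give the tertiary hydroperoxide.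

**Compound list**

1 | (R)-(−)-carvone | CC1=CC[C@@H](C(C)=C)CC1=O | starting material
2 | potassium (3R)-6-methyl-3-(prop-1-en-2-yl)cyclohexa-1,5-dien-1-olate (potassium dienolate of carvone) | [K+].[O-]C1=C[C@H](C(C)=C)CC=C1C | intermediate
3 | (5S,6S)-6-hydroxy-2-methyl-5-(prop-1-en-2-yl)cyclohex-2-en-1-one (trans-6-hydroxycarvone) | O[C@@H]1C(=O)C(C)=CC[C@H]1C(C)=C | intermediate
4 | isovaleric anhydride (3-methylbutanoic anhydride) | CC(C)CC(=O)OC(=O)CC(C)C | starting material
5 | (1S,6S)-3-methyl-2-oxo-6-(prop-1-en-2-yl)cyclohex-3-en-1-yl 3-methylbutanoate | CC(C)CC(=O)O[C@@H]1C(=O)C(C)=CC[C@H]1C(C)=C | intermediate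
6 | (1S,6S)-6-(3-hydroperoxyprop-1-en-2-yl)-3-methyl-2-oxocyclohex-3-en-1-yl 3-methylbutanoate | CC(C)CC(=O)O[C@@H]1C(=O)C(C)=CC[C@H]1C(=C)COO | intermediate
7 | (1S,6R)-6-[(2S)-2-(hydroxymethyl)oxiran-2-yl]-3-methyl-2-oxocyclohex-3-en-1-yl 3-methylbutanoate | CC(C)CC(=O)O[C@@H]1C(=O)C(C)=CC[C@H]1[C@]1(CO)CO1 | intermediate
8 | (1S,2S,6R)-2-hydroxy-6-[(2S)-2-(hydroxymethyl)oxiran-2-yl]-3-methylcyclohex-3-en-1-yl 3-methylbutanoate | CC(C)CC(=O)O[C@@H]1[C@@H](O)C(C)=CC[C@H]1[C@]1(CO)CO1 | intermediate
9 | (1R,2R,3S,4R,6S)-2-hydroxy-4-[(2S)-2-(hydroxymethyl)oxiran-2-yl]-1-methyl-7-oxabicyclo[4.1.0]heptan-3-yl 3-methylbutanoate | CC(C)CC(=O)O[C@@H]1[C@@H](O)[C@@]2(C)O[C@H]2C[C@H]1[C@]1(CO)CO1 | intermediate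
10 | (1R,2R,3S,4R,6S)-4-[(2R)-2-formyloxiran-2-yl]-2-hydroxy-1-methyl-7-oxabicyclo[4.1.0]heptan-3-yl 3-methylbutanoate | CC(C)CC(=O)O[C@@H]1[C@@H](O)[C@@]2(C)O[C@H]2C[C@H]1[C@]1(C=O)CO1 | intermediate
11 | allyl bromide (3-bromoprop-1-ene) | C=CCBr | starting material
12 | (1R,2R,3S,4R,6S)-2-hydroxy-4-[(2R)-2-(1-hydroxybut-3-en-1-yl)oxiran-2-yl]-1-methyl-7-oxabicyclo[4.1.0]heptan-3-yl 3-methylbutanoate (carbinol epimers) | CC(C)CC(=O)O[C@@H]1[C@@H](O)[C@@]2(C)O[C@H]2C[C@H]1[C@]1(C(O)CC=C)CO1 | intermediate
13 | 2-methyl-2-butene | CC=C(C)C | starting material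
14 | (1R,2R,3S,4R,6S)-2-hydroxy-4-[(2R)-2-(1-hydroxy-4-methylpent-3-en-1-yl)oxiran-2-yl]-1-methyl-7-oxabicyclo[4.1.0]heptan-3-yl 3-methylbutanoate (carbinol epimers) | CC(C)CC(=O)O[C@@H]1[C@@H](O)[C@@]2(C)O[C@H]2C[C@H]1[C@]1(C(O)CC=C(C)C)CO1 | intermediate
15 | (1S,3S,4R,6S)-1-methyl-4-[(2R)-2-(4-methylpent-3-enoyl)oxiran-2-yl]-2-oxo-7-oxabicyclo[4.1.0]heptan-3-yl 3-methylbutanoate | CC(C)CC(=O)O[C@@H]1C(=O)[C@@]2(C)O[C@H]2C[C@H]1[C@]1(C(=O)CC=C(C)C)CO1 | intermediate
16 | (1S,3S,4R,6S)-4-{(2R)-2-[(2E)-4-hydroperoxy-4-methylpent-2-enoyl]oxiran-2-yl}-1-methyl-2-oxo-7-oxabicyclo[4.1.0]heptan-3-yl 3-methylbutanoate (CNP0131119.1) | CC(C)CC(=O)O[C@@H]1C(=O)[C@@]2(C)O[C@H]2C[C@H]1[C@]1(C(=O)/C=C/C(C)(C)OO)CO1 | target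

**Step count and risks**

Total step count: 10. Longest linear sequence: 10 steps, from (R)-carvone 1 to 16.

The three steps most likely to fail:

Step 3 (key step). The ene reaction of a 1,1-disubstituted alkene with singlet oxygen is slow, so conversion may stall while the sensitiser bleaches. The primary hydroperoxide may also dehydrate to the enal on titanium, and oxygen transfer during the induction period may be incomplete or weakly face-selective. The fallback sets out from 5 and comes back to the route at 7. Allylic oxidation of the isopropenyl methyl group of 5 with catalytic SeO2 and t-BuOOH (CH2Cl2, rt, run to partial conversion with recovery of 5) gives allylic alcohol F1. A conventional catalytic Sharpless asymmetric epoxidation of F1 (Ti(OiPr)4, L-(+)-DET, t-BuOOH, 4 Å MS, CH2Cl2, −20 °C) then gives 7 with the same tartrate-controlled facial sense.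

Step 10. Hydrogen abstraction may be poorly regioselective: abstraction from the cis-methyl group would give the secondary C10 hydroperoxide with a terminal alkene. In addition, 15 may isomerise to the conjugated enone before it reacts. The fallback sets out from 10 and comes back at 16, and replaces the ene reaction by a hydrogen-atom-transfer peroxidation. Hydrozirconation of 2-methylbut-1-en-3-yne (Cp2Zr(H)Cl), transmetalation with Me2Zn and addition to aldehyde 10 gives dienyl carbinol F2. Dess–Martin oxidation of both carbinols gives the cross-conjugated dienone F3. Mukaiyama–Isayama hydroperoxysilylation (Co(thd)2 cat., O2, Et3SiH, 1,2-dichloroethane, rt) transfers a hydrogen atom to the terminal methylene and traps the delocalised radical with O2 at the tertiary carbon, giving triethylsilyl peroxide F4. HF·pyridine in THF at 0 °C removes the silyl group and gives 16.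

Step 1. Facial selectivity of oxygen transfer to the enolate may be only moderate, and part of the enolate may be consumed by addition to the sulfonimine by-product. The fallback sets out from 1 and comes back at 5. Manganese(III) acetate-mediated α′-acyloxylation of the enone in the presence of isovaleric acid (Mn(OAc)3·2H2O, isovaleric acid, benzene, reflux with water removal) forms the ester C–O bond directly through the Mn(III) enolate. The epimerisable α′-centre can settle to the trans diequatorial isomer 5. No new compound is made (F0).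

**Further compounds**

F1 | step 3 | (1S,6S)-6-(3-hydroxyprop-1-en-2-yl)-3-methyl-2-oxocyclohex-3-en-1-yl 3-methylbutanoate | CC(C)CC(=O)O[C@@H]1C(=O)C(C)=CC[C@H]1C(=C)CO
F2 | step 10 | (1R,2R,3S,4R,6S)-2-hydroxy-4-{(2R)-2-[(2E)-1-hydroxy-4-methylpenta-2,4-dien-1-yl]oxiran-2-yl}-1-methyl-7-oxabicyclo[4.1.0]heptan-3-yl 3-methylbutanoate (carbinol epimers) | CC(C)CC(=O)O[C@@H]1[C@@H](O)[C@@]2(C)O[C@H]2C[C@H]1[C@]1(C(O)/C=C/C(C)=C)CO1
F3 | step 10 | (1S,3S,4R,6S)-1-methyl-4-{(2R)-2-[(2E)-4-methylpenta-2,4-dienoyl]oxiran-2-yl}-2-oxo-7-oxabicyclo[4.1.0]heptan-3-yl 3-methylbutanoate | CC(C)CC(=O)O[C@@H]1C(=O)[C@@]2(C)O[C@H]2C[C@H]1[C@]1(C(=O)/C=C/C(C)=C)CO1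
F4 | step 10 | (1S,3S,4R,6S)-1-methyl-4-{(2R)-2-[(2E)-4-methyl-4-(triethylsilylperoxy)pent-2-enoyl]oxiran-2-yl}-2-oxo-7-oxabicyclo[4.1.0]heptan-3-yl 3-methylbutanoate | CC(C)CC(=O)O[C@@H]1C(=O)[C@@]2(C)O[C@H]2C[C@H]1[C@]1(C(=O)/C=C/C(C)(C)OO[Si](CC)(CC)CC)CO1
F0 | step 1 | none | none
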